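**Plan**
1. Ring numbering used: C1 ring C=O, C2 propanoyl, C3 C–OH, C4 prenyl, C5 C–OH, C6 two prenyls. The retrosynthesis cuts first the C2–propanoyl bond, then the ring bond C3–C4, then the two C6–prenyl bonds, and last C5–C6.
2. Enabling feature: C1–C2–C3 form a β-keto acid unit that can be carried as a 2,2-dimethyl-1,3-dioxin-4-one, a latent acylketene at C3. C6 is quaternary, so the C5 ketone can enolise only toward C4; C3 and C4 are therefore the one electrophile/nucleophile pair able to close the six-membered ring.
3. Forward: C5–C6 by γ-acylation of the dioxinone dienolate, then gem-diprenylation at C6. In the key step loss of acetone unmasks the acylketene, which is captured through the C5 oxygen as a 2H-pyran-2,4-dione (the skeleton that is easy to build) and transposed by base from O to C, so that C3–C4 closes the only ring. C2-propanoylation finishes.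
4. The helper dioxinone ring leaves as acetone in the key step itself; no protecting group is used.
5. Stereochemistry: the target is achiral and has no stereogenic alkene, so nothing has to be set; the exocyclic alkene of the transient lactone is consumed again.

Key step: step 4

Remark: the target is treated in the tautomeric form of the given SMILES; prenyl means 3-methylbut-2-en-1-yl.

Step 1
Reactants: 1 5-methylhex-4-enoic acid
Product: 2 5-methylhex-4-enoyl chloride
Conditions: (COCl)2 (1.2 equiv), DMF (cat.), CH2Cl2, 0 °C to rt; concentrate, use crude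
Reagents that add atoms: oxalyl chloride, ClC(=O)C(=O)Cl
Why: DMF-catalysed (Vilsmeier-type) conversion of a carboxylic acid into its chloride should leave the trisubstituted alkene untouched when the HCl is swept out.

Step 2
Reactants: 3 2,2,6-trimethyl-4H-1,3-dioxin-4-one (2.2 equiv); 2 5-methylhex-4-enoyl chloride
Product: 5 2,2-dimethyl-6-(6-methyl-2-oxohept-5-en-1-yl)-4H-1,3-dioxin-4-one, via lithium dienolate 4 (not isolated)
Conditions: LiN(SiMe3)2 (2.2 equiv), THF, -78 °C; then 2 (1.0 equiv), -78 to -20 °C; aq. NH4Cl
Reagents that add atoms: none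
Why: Claisen-type C-acylation of the extended (vinylogous) ester enolate at its γ-carbon forms the future C5–C6 bond, the second equivalent of dienolate deprotonating the more acidic keto-dioxinone and so preventing double acylation.

Step 3
Reactants: 5 2,2-dimethyl-6-(6-methyl-2-oxohept-5-en-1-yl)-4H-1,3-dioxin-4-one; 6 1-bromo-3-methylbut-2-ene (2.5 equiv)
Product: 7 6-[2,10-dimethyl-5-(3-methylbut-2-en-1-yl)-6-oxoundeca-2,9-dien-5-yl]-2,2-dimethyl-4H-1,3-dioxin-4-one
Conditions: Cs2CO3 (3 equiv), DMF, 0 °C to rt
Reagents that add atoms: none
Why: Two successive SN2 C-alkylations of the methylene flanked by the ketone and the vinylogous ester carbon by the soft allylic bromide should create the quaternary future C6, which bears two identical prenyl groups and is therefore no stereocentre.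

Step 4
Reactants: 7 6-[2,10-dimethyl-5-(3-methylbut-2-en-1-yl)-6-oxoundeca-2,9-dien-5-yl]-2,2-dimethyl-4H-1,3-dioxin-4-one
Product: 10 3,5-dihydroxy-4,6,6-tris(3-methylbut-2-en-1-yl)cyclohexa-2,4-dien-1-one, via acylketene 8 (not isolated), via enol lactone 9 (not isolated)
Conditions: PhMe (0.02 M), 110 °C, N2 sweep; then DBU (1.5 equiv), 110 °C; 1 M HCl work-up under N2
Reagents that add atoms: none
Why: Proposed new method: heating cleaves the 1,3-dioxin-4-one of 7 by retro-[4+2] loss of acetone to acylketene 8, whose sp carbon (future C3) is first taken by the oxygen of the C5 ketone to give enol lactone 9; DBU then reopens 9 by E1cB (enolate of the C5 ketone as leaving group) to the ketene/enolate pair, which recloses through carbon, so that the C4 enolate acylates C3 and the C3–C4 bond closes the carbocycle. The closest known reaction types are the thermolysis of keto-dioxinones to 2-pyranones through captured acylketenes and the base-mediated enol-lactone to cyclic 1,3-diketone (Claisen-type pyranone to phloroglucinol) transposition; their union in one flask, ending with a simple ketone enolate as the carbon nucleophile, is the unproven part. The six-membered carbocycle is closed in a 6-(enolendo)-exo-dig mode at the ketene carbon (9 beforehand in a 6-exo-dig mode through oxygen). No stereocentre is formed and the exocyclic alkene of 9 is consumed. The step needs C- over O-acylation and attack by C4 only: C6 is quaternary, so the C5 ketone can enolise only toward C4, and the enol ester 9 is a reversible acyl donor whereas the C-acylated trione is withdrawn as its stable vinylogous-acid salt. High dilution and removal of acetone should hold back ketene dimerisation and return to 7, and the prenyl alkenes are too weakly nucleophilic to compete with the carbonyl oxygen.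

Step 5
Reactants: 10 3,5-dihydroxy-4,6,6-tris(3-methylbut-2-en-1-yl)cyclohexa-2,4-dien-1-one; 11 propanoic acid (1.05 equiv)
Product: 13 postlupulone [3,5-dihydroxy-4,6,6-tris(3-methylbut-2-en-1-yl)-2-propanoylcyclohexa-2,4-dien-1-one], via enol propanoate 12 (not isolated)
Conditions: DCC (1.1 equiv), DMAP (1.2 equiv), CH2Cl2, 0 °C to rt; dilute HCl wash
Reagents that add atoms: none
Why: Carbodiimide O-acylation of the vinylogous acid (Steglich-type) followed by DMAP-mediated 1,3 O-to-C acyl migration should place the propanoyl group on C2, the only unsubstituted ring carbon between two oxygenated carbons, the chelated β-triketone enol being the thermodynamic product.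

**Compound list**
1 | 5-methylhex-4-enoic acid | CC(C)=CCCC(=O)O | starting material
2 | 5-methylhex-4-enoyl chloride | CC(C)=CCCC(=O)Cl | intermediate
3 | 2,2,6-trimethyl-4H-1,3-dioxin-4-one | CC1=CC(=O)OC(C)(C)O1 | starting material
4 | lithium 2,2-dimethyl-6-methylidene-6H-1,3-dioxin-4-olate (lithium dienolate of 3) | [Li+].[O-]C1=CC(=C)OC(C)(C)O1 | intermediate
5 | 2,2-dimethyl-6-(6-methyl-2-oxohept-5-en-1-yl)-4H-1,3-dioxin-4-one | CC(C)=CCCC(=O)CC1=CC(=O)OC(C)(C)O1 | intermediate
6 | 1-bromo-3-methylbut-2-ene (prenyl bromide) | CC(C)=CCBr | starting material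
7 | 6-[2,10-dimethyl-5-(3-methylbut-2-en-1-yl)-6-oxoundeca-2,9-dien-5-yl]-2,2-dimethyl-4H-1,3-dioxin-4-one | CC(C)=CCCC(=O)C(CC=C(C)C)(CC=C(C)C)C1=CC(=O)OC(C)(C)O1 | intermediate
8 | 9-methyl-4,4-bis(3-methylbut-2-en-1-yl)deca-1,8-diene-1,3,5-trione (acylketene) | O=C=CC(=O)C(CC=C(C)C)(CC=C(C)C)C(=O)CCC=C(C)C | intermediate
9 | (6Z)-6-(4-methylpent-3-en-1-ylidene)-5,5-bis(3-methylbut-2-en-1-yl)oxane-2,4-dione (enol lactone) | O=C1CC(=O)C(CC=C(C)C)(CC=C(C)C)/C(O1)=C/CC=C(C)C | intermediate
10 | 3,5-dihydroxy-4,6,6-tris(3-methylbut-2-en-1-yl)cyclohexa-2,4-dien-1-one | O=C1C=C(O)C(CC=C(C)C)=C(O)C1(CC=C(C)C)CC=C(C)C | intermediate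
11 | propanoic acid | CCC(=O)O | starting material
12 | 5-hydroxy-4,4,6-tris(3-methylbut-2-en-1-yl)-3-oxocyclohexa-1,5-dien-1-yl propanoate (enol propanoate) | CCC(=O)OC1=CC(=O)C(CC=C(C)C)(CC=C(C)C)C(O)=C1CC=C(C)C | intermediate
13 | postlupulone, 3,5-dihydroxy-4,6,6-tris(3-methylbut-2-en-1-yl)-2-propanoylcyclohexa-2,4-dien-1-one | CCC(=O)C1=C(O)C(CC=C(C)C)=C(O)C(CC=C(C)C)(CC=C(C)C)C1=O | target

Total step count: 5
Longest linear sequence: 5 steps (1 to 2 to 5 to 7 to 10 to 13)

**Steps most likely to fail**

1. Step 4 (proposed new method). What may go wrong: dimerisation of the ketene, or its capture by a prenyl alkene, before the ketone oxygen reaches it; stalling of the O-to-C transposition at the enol-lactone salt. Fallback with known chemistry, from 7 back to 10: 7 would be heated in toluene with methanol (110 °C) so that the acylketene is intercepted by the alcohol, the standard external trapping of dioxinone-derived ketenes. This should give methyl 9-methyl-4,4-bis(3-methylbut-2-en-1-yl)-3,5-dioxodec-8-enoate F1. Dieckmann condensation of F1 (NaOMe, MeOH, 65 °C), the classical entry to cyclohexane-1,3,5-triones from 3,5-dioxo esters, would then close the same C3–C4 bond with loss of methanol and deliver 10.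

2. Step 3. What may go wrong: O-alkylation of the ambident enolate, and arrest after the first alkylation because the second one has to build a quaternary carbon. Fallback, from 5 back to 7: the second C–C bond would be made by π-allyl chemistry instead of SN2 displacement. Mono-alkylation of 5 (K2CO3, acetone, 1 equiv of 6) should give rac-6-(2,10-dimethyl-6-oxoundeca-2,9-dien-5-yl)-2,2-dimethyl-4H-1,3-dioxin-4-one F2. Tsuji–Trost allylation of F2 with methyl 3-methylbut-2-en-1-yl carbonate and Pd(PPh3)4 (zerovalent palladium, THF, rt), in which the soft enolate attacks the unsubstituted terminus of the π-prenyl complex through carbon, should then give 7.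

3. Step 5. What may go wrong: arrest at the enol ester, over-acylation on oxygen, or competing acyl transfer to C4. Fallback, from 7 back to 13: the order of transposition and acylation would be inverted. Thermolysis of 7 without base lets 9 be isolated. 9 has a single nucleophilic carbon (the future C2), which would be acylated with 11, DCC and DMAP, the usual 3-acylation of 4-hydroxy-2-pyranones, to give (6Z)-4-hydroxy-6-(4-methylpent-3-en-1-ylidene)-5,5-bis(3-methylbut-2-en-1-yl)-3-propanoyl-5,6-dihydro-2H-pyran-2-one F3. NaOMe in MeOH would then effect the enol-lactone to β-triketone transposition of F3, an isomerisation that forms C3–C4 and ends at 13.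

**Further compounds**
F1 | step 4 | methyl 9-methyl-4,4-bis(3-methylbut-2-en-1-yl)-3,5-dioxodec-8-enoate | COC(=O)CC(=O)C(CC=C(C)C)(CC=C(C)C)C(=O)CCC=C(C)C
F2 | step 3 | rac-6-(2,10-dimethyl-6-oxoundeca-2,9-dien-5-yl)-2,2-dimethyl-4H-1,3-dioxin-4-one | CC(C)=CCCC(=O)C(CC=C(C)C)C1=CC(=O)OC(C)(C)O1
F3 | step 5 | (6Z)-4-hydroxy-6-(4-methylpent-3-en-1-ylidene)-5,5-bis(3-methylbut-2-en-1-yl)-3-propanoyl-5,6-dihydro-2H-pyran-2-one | CCC(=O)C1=C(O)C(CC=C(C)C)(CC=C(C)C)/C(OC1=O)=C/CC=C(C)C
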